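The oxolane ring (O1, C2 bearing the trimethoxyphenyl ring, C3 bearing CH2OH, C4 bearing the dimethoxybenzyl group, C5) is closed at C2–C3 by a dirhodium-catalysed intramolecular carbene C–H insertion. The step exploits the C2–H bond, activated by O1 and the aryl ring, and the cis C3/C4 side chains, which are tied back as a temporary γ-lactone. The precursor is an α-diazo-γ-butyrolactone whose carbonyl is the future CH2OH carbon, whose aryl carbinol carbon is the future benzylic CH2, and whose C4 carries a 3,4,5-trimethoxybenzyloxymethyl arm. One operation forms C2–C3 and sets C2 and C3 all-cis; lactone hydrogenolysis and borane reduction finish.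

Key step: step 8

Remark: the target descriptors are read as (2R,3R,4R), which places the aryl group at C2, the hydroxymethyl group at C3 and the benzyl group at C4 on one face of the oxolane ring; the lactone carbinol centre made in step 2 is temporary and is erased in step 9.

Step 1
Reactants: 1 (S)-4-benzyl-1,3-oxazolidin-2-one; 2 methyl 4-chloro-4-oxobutanoate
Product: 3 methyl 4-[(4S)-4-benzyl-2-oxo-1,3-oxazolidin-3-yl]-4-oxobutanoate
Conditions: n-BuLi, THF, −78 °C; then 2, −78 to 0 °C
Reagents that add atoms: none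
Why: N-acylation of the lithiated oxazolidinone by the acid chloride (imide formation for an Evans auxiliary) should be far faster than attack at the methyl ester, and no stereocentre is formed or touched.

Step 2
Reactants: 3 methyl 4-[(4S)-4-benzyl-2-oxo-1,3-oxazolidin-3-yl]-4-oxobutanoate; 4 3,4-dimethoxybenzaldehyde
Product: 6 (4S)-4-benzyl-3-{[(2S,3S)-2-(3,4-dimethoxyphenyl)-5-oxooxolan-3-yl]carbonyl}-1,3-oxazolidin-2-one, via syn-aldol adduct 5 (not isolated)
Conditions: Bu2BOTf, i-Pr2NEt, CH2Cl2, 0 °C; 4, −78 to 0 °C; pH 7 buffer, MeOH, 30% H2O2, 0 °C; then p-TsOH (cat.), CH2Cl2, rt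
Reagents that add atoms: none
Why: Evans syn-aldol then lactonization: the boron Z-enolate of the imide (the ester is not enolized) reacts through a closed Zimmerman–Traxler chair on the face away from the benzyl group of the auxiliary to set both new centres (S,S), and the benzylic hydroxyl then closes onto the methyl ester, the syn adduct necessarily giving the trans-2,3-disubstituted lactone.

Step 3
Reactants: 6 (4S)-4-benzyl-3-{[(2S,3S)-2-(3,4-dimethoxyphenyl)-5-oxooxolan-3-yl]carbonyl}-1,3-oxazolidin-2-one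
Product: 8 (2S,3S)-2-(3,4-dimethoxyphenyl)-5-oxooxolane-3-carboxylic acid, via peroxy acid 7 (not isolated)
Conditions: LiOH, 30% H2O2, THF/H2O, 0 °C; Na2SO3 (aq); HCl to pH 2
Reagents that add atoms: hydrogen peroxide, OO (acting as lithium hydroperoxide)
Why: Hydroperoxide cleavage of the N-acyl oxazolidinone (auxiliary removal) attacks the exocyclic imide carbonyl selectively, sulfite reduces the peroxy acid, and any lactone opened by base recloses on acidification, so neither centre is touched.

Step 4
Reactants: 8 (2S,3S)-2-(3,4-dimethoxyphenyl)-5-oxooxolane-3-carboxylic acid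
Product: 9 (4R,5S)-5-(3,4-dimethoxyphenyl)-4-(hydroxymethyl)oxolan-2-one
Conditions: BH3·SMe2, THF, 0 °C to rt; then MeOH
Reagents that add atoms: none
Why: Chemoselective borane reduction of a carboxylic acid (through the acyloxyborane) in the presence of the lactone, under non-basic conditions that avoid translactonization; no stereocentre is affected.

Step 5
Reactants: 10 (3,4,5-trimethoxyphenyl)methanol
Product: 11 (3,4,5-trimethoxyphenyl)methyl 2,2,2-trichloroacetimidate
Conditions: Cl3CCN, DBU (cat.), CH2Cl2, 0 °C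
Reagents that add atoms: trichloroacetonitrile, N#CC(Cl)(Cl)Cl
Why: Base-catalysed addition of the benzylic alkoxide to the electron-poor nitrile (trichloroacetimidate formation) is general for primary alcohols.

Step 6
Reactants: 9 (4R,5S)-5-(3,4-dimethoxyphenyl)-4-(hydroxymethyl)oxolan-2-one; 11 (3,4,5-trimethoxyphenyl)methyl 2,2,2-trichloroacetimidate
Product: 12 (4R,5S)-5-(3,4-dimethoxyphenyl)-4-{[(3,4,5-trimethoxyphenyl)methoxy]methyl}oxolan-2-one
Conditions: TfOH (cat.), CH2Cl2, −20 to 0 °C
Reagents that add atoms: none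
Why: Acid-catalysed trichloroacetimidate benzylation transfers the benzyl group to the primary hydroxyl without base, so the β-hydroxymethyl lactone cannot translactonize and no stereocentre is touched.

Step 7
Reactants: 12 (4R,5S)-5-(3,4-dimethoxyphenyl)-4-{[(3,4,5-trimethoxyphenyl)methoxy]methyl}oxolan-2-one
Product: 14 (4R,5S)-3-diazo-5-(3,4-dimethoxyphenyl)-4-{[(3,4,5-trimethoxyphenyl)methoxy]methyl}oxolan-2-one, via trifluoroacetyl lactone 13 (not isolated)
Conditions: LiN(SiMe3)2, THF, −78 °C; CF3CO2CH2CF3; 5% HCl work-up; then MsN3, Et3N, H2O, MeCN, rt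
Reagents that add atoms: 2,2,2-trifluoroethyl trifluoroacetate, O=C(OCC(F)(F)F)C(F)(F)F (its atoms stay only in 13); methanesulfonyl azide, CS(=O)(=O)N=[N+]=[N-]
Why: Deacylative Regitz-type diazo transfer: C-trifluoroacetylation of the lactone enolate activates the α-position, the sulfonyl azide transfers N2 and the trifluoroacetyl group leaves as the N-sulfonyl amide, while the lactone β- and γ-centres carry no β-leaving group and stay intact.

Step 8
Reactants: 14 (4R,5S)-3-diazo-5-(3,4-dimethoxyphenyl)-4-{[(3,4,5-trimethoxyphenyl)methoxy]methyl}oxolan-2-one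
Product: 15 (3S,3aR,6R,6aS)-3-(3,4-dimethoxyphenyl)-6-(3,4,5-trimethoxyphenyl)tetrahydro-1H,3H-furo[3,4-c]furan-1-one (cis-fused; 3-aryl exo; 6-aryl endo)
Conditions: Rh2(OAc)4 (2 mol %), CH2Cl2, rt, slow addition of 14
Reagents that add atoms: none
Why: Rh2(OAc)4 extrudes N2 from the diazo lactone to give an electrophilic rhodium-bound carbene at the lactone α-carbon (future C3), which inserts through a concerted, asynchronous three-centre transition state with hydride-transfer character into the C–H bond of the benzylic ether carbon (future C2), a bond made hydridic by O1 and the 3,4,5-trimethoxyphenyl ring. The closest known reaction type is the dirhodium-catalysed intramolecular 1,5-C–H insertion of α-diazo-γ-butyrolactones that carry a 4-(benzyloxymethyl) arm, which delivers endo,exo-diaryl furofuranones. The oxolane ring closes as a five-membered ring by 1,5-insertion along the chain C3–C4–C5–O1–C2 and, being annulated to the five-membered lactone, can only be cis-fused, so the existing C4 centre fixes C3 with its carbonyl carbon cis to the C4 carbinol carbon. At C2 the aryl group is turned away from the bulky dirhodium core, which sits on the convex face where the transferred hydrogen ends up, and therefore lands on the concave face, cis to the lactone carbonyl, completing the all-cis C2/C3/C4 array. The step needs site selectivity over 1,2-hydride migration from C4–H (butenolide), over cyclopropanation or aromatic substitution of the two electron-rich rings and over oxonium ylide formation at O1; the 1,5-disposition of the doubly activated C–H bond, the four-membered ring that an O1 ylide would require, and slow addition to an electrophilic carboxylate catalyst in a non-coordinating solvent are what secure it.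

Step 9
Reactants: 15 (3S,3aR,6R,6aS)-3-(3,4-dimethoxyphenyl)-6-(3,4,5-trimethoxyphenyl)tetrahydro-1H,3H-furo[3,4-c]furan-1-one
Product: 16 (2R,3S,4R)-4-[(3,4-dimethoxyphenyl)methyl]-2-(3,4,5-trimethoxyphenyl)oxolane-3-carboxylic acid
Conditions: H2 (1 atm), 10% Pd/C, EtOAc, rt
Reagents that add atoms: none
Why: Hydrogenolysis of the benzylic C–O bond of the γ-aryl lactone (acyloxy leaving group on the electron-rich 3,4-dimethoxyphenyl carbon) should be much faster than cleavage of the C2–O1 ether at the less activated 3,4,5-trimethoxyphenyl carbon; it erases the temporary carbinol centre and leaves C2, C3 and C4 untouched.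

Step 10
Reactants: 16 (2R,3S,4R)-4-[(3,4-dimethoxyphenyl)methyl]-2-(3,4,5-trimethoxyphenyl)oxolane-3-carboxylic acid
Product: 17 [(2R,3R,4R)-4-[(3,4-dimethoxyphenyl)methyl]-2-(3,4,5-trimethoxyphenyl)oxolan-3-yl]methanol
Conditions: BH3·THF, THF, 0 °C to rt; then MeOH
Reagents that add atoms: none
Why: Borane reduction of the carboxylic acid to the primary alcohol is non-basic, so the C3 centre flanked by two cis substituents cannot epimerize through an enolate.

Compound list

1 | (S)-4-benzyl-1,3-oxazolidin-2-one | O=C1N[C@@H](Cc2ccccc2)CO1 | starting material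
2 | methyl 4-chloro-4-oxobutanoate | COC(=O)CCC(=O)Cl | starting material
3 | methyl 4-[(4S)-4-benzyl-2-oxo-1,3-oxazolidin-3-yl]-4-oxobutanoate | COC(=O)CCC(=O)N1C(=O)OC[C@@H]1Cc1ccccc1 | intermediate
4 | 3,4-dimethoxybenzaldehyde | COc1ccc(C=O)cc1OC | starting material
5 | methyl (3S,4S)-3-{[(4S)-4-benzyl-2-oxo-1,3-oxazolidin-3-yl]carbonyl}-4-(3,4-dimethoxyphenyl)-4-hydroxybutanoate (syn-aldol adduct, not isolated) | COC(=O)C[C@H](C(=O)N1C(=O)OC[C@@H]1Cc1ccccc1)[C@H](O)c1ccc(OC)c(OC)c1 | intermediate
6 | (4S)-4-benzyl-3-{[(2S,3S)-2-(3,4-dimethoxyphenyl)-5-oxooxolan-3-yl]carbonyl}-1,3-oxazolidin-2-one (trans lactone) | O=C1O[C@H](c2ccc(OC)c(OC)c2)[C@@H](C(=O)N2C(=O)OC[C@@H]2Cc2ccccc2)C1 | intermediate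
7 | (2S,3S)-2-(3,4-dimethoxyphenyl)-5-oxooxolane-3-carboperoxoic acid (peroxy acid, not isolated) | O=C1O[C@H](c2ccc(OC)c(OC)c2)[C@@H](C(=O)OO)C1 | intermediate
8 | (2S,3S)-2-(3,4-dimethoxyphenyl)-5-oxooxolane-3-carboxylic acid (trans) | O=C1O[C@H](c2ccc(OC)c(OC)c2)[C@@H](C(=O)O)C1 | intermediate
9 | (4R,5S)-5-(3,4-dimethoxyphenyl)-4-(hydroxymethyl)oxolan-2-one (trans) | O=C1O[C@H](c2ccc(OC)c(OC)c2)[C@@H](CO)C1 | intermediate
10 | (3,4,5-trimethoxyphenyl)methanol | COc1cc(CO)cc(OC)c1OC | starting material
11 | (3,4,5-trimethoxyphenyl)methyl 2,2,2-trichloroacetimidate | COc1cc(COC(=N)C(Cl)(Cl)Cl)cc(OC)c1OC | intermediate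
12 | (4R,5S)-5-(3,4-dimethoxyphenyl)-4-{[(3,4,5-trimethoxyphenyl)methoxy]methyl}oxolan-2-one | O=C1O[C@H](c2ccc(OC)c(OC)c2)[C@@H](COCc2cc(OC)c(OC)c(OC)c2)C1 | intermediate
13 | (4R,5S)-5-(3,4-dimethoxyphenyl)-3-(trifluoroacetyl)-4-{[(3,4,5-trimethoxyphenyl)methoxy]methyl}oxolan-2-one (C3 epimers and enol, not isolated) | O=C1O[C@H](c2ccc(OC)c(OC)c2)[C@@H](COCc2cc(OC)c(OC)c(OC)c2)C1C(=O)C(F)(F)F | intermediate
14 | (4R,5S)-3-diazo-5-(3,4-dimethoxyphenyl)-4-{[(3,4,5-trimethoxyphenyl)methoxy]methyl}oxolan-2-one | O=C1O[C@H](c2ccc(OC)c(OC)c2)[C@@H](COCc2cc(OC)c(OC)c(OC)c2)C1=[N+]=[N-] | intermediate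
15 | (3S,3aR,6R,6aS)-3-(3,4-dimethoxyphenyl)-6-(3,4,5-trimethoxyphenyl)tetrahydro-1H,3H-furo[3,4-c]furan-1-one (cis-fused, 3-aryl exo, 6-aryl endo) | O=C1O[C@H](c2ccc(OC)c(OC)c2)[C@H]3CO[C@@H](c4cc(OC)c(OC)c(OC)c4)[C@@H]13 | intermediate
16 | (2R,3S,4R)-4-[(3,4-dimethoxyphenyl)methyl]-2-(3,4,5-trimethoxyphenyl)oxolane-3-carboxylic acid (all-cis) | COc1ccc(C[C@H]2CO[C@@H](c3cc(OC)c(OC)c(OC)c3)[C@H]2C(=O)O)cc1OC | intermediate
17 | [(2R,3R,4R)-4-[(3,4-dimethoxyphenyl)methyl]-2-(3,4,5-trimethoxyphenyl)oxolan-3-yl]methanol (all-cis) | COc1ccc(C[C@H]2CO[C@@H](c3cc(OC)c(OC)c(OC)c3)[C@H]2CO)cc1OC | target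

Total step count: 10. Longest linear sequence: 9 steps (steps 1–4 and 6–10; step 5 prepares the benzylating agent).

Steps most likely to fail

1. Step 8. The carbene may be diverted by 1,2-hydride migration from C4–H to a butenolide, or the insertion may show insufficient endo selectivity at C2. The fallback sets out from 9 and returns at 15; it closes the oxolane at O1–C2 instead and delivers the C2 hydrogen last. Alcohol 9 would be silylated (t-BuMe2SiCl, imidazole, DMF) to the tert-butyldimethylsilyl ether F1. Its lithium enolate (LiN(SiMe3)2, THF, −78 °C) would be C-acylated with 3,4,5-trimethoxybenzoyl chloride to the 3-aroyl lactone F2. Desilylation (HF·pyridine, THF) should let the freed hydroxyl add to the ketone, the epimerizable C3 adjusting to the only possible cis ring fusion, to give the bicyclic hemiketal F3. Ionic hydrogenation (Et3SiH, BF3·OEt2, CH2Cl2, −78 °C) should then reduce the derived oxocarbenium ion from the convex face, placing the aryl group on the concave face and giving 15.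

2. Step 9. Hydrogenolysis may fail to distinguish the two benzylic C–O bonds, with over-reduction by cleavage of C2–O1, or may stall on the hindered bicycle. The fallback sets out from 15 and returns at 17; it replaces hydrogenolysis by radical deoxygenation. LiAlH4 (THF, 0 °C) should reduce 15 to the diol F4. The primary hydroxyl would be silylated selectively (t-BuMe2SiCl, imidazole, CH2Cl2, 0 °C) to the mono-silyl ether F5. The benzylic alcohol would be converted (NaH, CS2, MeI, THF) to the S-methyl xanthate F6. Barton–McCombie deoxygenation (Bu3SnH, AIBN, toluene, 80 °C) should give the silyl ether F7, and Bu4NF (THF) would then release 17.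

3. Step 6. Acid-catalysed benzyl transfer may be accompanied by Friedel–Crafts benzylation of the dimethoxyphenyl ring or by acid-induced ionization at the lactone carbinol carbon. The fallback sets out from 9 and returns at 12; it builds the ether by reductive etherification instead of alkylation. Alcohol 9 would be converted (Me3SiCl, Et3N, CH2Cl2) to the trimethylsilyl ether F8. F8 would be combined with 3,4,5-trimethoxybenzaldehyde and Et3SiH under BiBr3 catalysis (MeCN, rt); the silyl ether should add to the activated aldehyde and the resulting oxocarbenium ion be reduced by the silane to give 12.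

Further compounds

F1 | step 8 | (4R,5S)-4-({[tert-butyl(dimethyl)silyl]oxy}methyl)-5-(3,4-dimethoxyphenyl)oxolan-2-one | O=C1O[C@H](c2ccc(OC)c(OC)c2)[C@@H](CO[Si](C)(C)C(C)(C)C)C1
F2 | step 8 | (4R,5S)-4-({[tert-butyl(dimethyl)silyl]oxy}methyl)-5-(3,4-dimethoxyphenyl)-3-(3,4,5-trimethoxybenzoyl)oxolan-2-one (C3 epimers and enol) | O=C1O[C@H](c2ccc(OC)c(OC)c2)[C@@H](CO[Si](C)(C)C(C)(C)C)C1C(=O)c1cc(OC)c(OC)c(OC)c1
F3 | step 8 | (3S,3aR,6aS)-3-(3,4-dimethoxyphenyl)-6-hydroxy-6-(3,4,5-trimethoxyphenyl)tetrahydro-1H,3H-furo[3,4-c]furan-1-one (cis-fused hemiketal, either configuration at C6) | O=C1O[C@H](c2ccc(OC)c(OC)c2)[C@H]3COC(O)(c4cc(OC)c(OC)c(OC)c4)[C@@H]13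
F4 | step 9 | [(2R,3R,4R)-4-[(S)-(3,4-dimethoxyphenyl)(hydroxy)methyl]-2-(3,4,5-trimethoxyphenyl)oxolan-3-yl]methanol | COc1ccc([C@@H](O)[C@H]2CO[C@@H](c3cc(OC)c(OC)c(OC)c3)[C@H]2CO)cc1OC
F5 | step 9 | primary tert-butyldimethylsilyl ether of diol F4 | COc1ccc([C@@H](O)[C@H]2CO[C@@H](c3cc(OC)c(OC)c(OC)c3)[C@H]2CO[Si](C)(C)C(C)(C)C)cc1OC
F6 | step 9 | O-benzylic S-methyl xanthate of F5 | COc1ccc([C@@H](OC(=S)SC)[C@H]2CO[C@@H](c3cc(OC)c(OC)c(OC)c3)[C@H]2CO[Si](C)(C)C(C)(C)C)cc1OC
F7 | step 9 | tert-butyldimethylsilyl ether of 17 | COc1ccc(C[C@H]2CO[C@@H](c3cc(OC)c(OC)c(OC)c3)[C@H]2CO[Si](C)(C)C(C)(C)C)cc1OC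
F8 | step 6 | (4R,5S)-5-(3,4-dimethoxyphenyl)-4-{[(trimethylsilyl)oxy]methyl}oxolan-2-one | O=C1O[C@H](c2ccc(OC)c(OC)c2)[C@@H](CO[Si](C)(C)C)C1
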